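**Plan**

- Retrosynthesis first cuts the two aryl–C(=O) bonds together (ring A–pentanoyl, ring B–butanoyl), which leads back to the O-acyl groups of a mixed diester. It then cuts the bond between ring A and the CH2 bridge; the bridge carbon is a formyl group on ring B.
- The feature that allows the double shift: on each ring the ketone carbon sits on a ring carbon between two oxygen-bearing carbons. In the diester that carbon is the only ring C–H, ortho to the ester oxygen, while the other ortho carbon carries the CH2 bridge and the para carbon a methyl group.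
- Forward: no ring is built. Each benzene ring gets its third oxygen by iridium-catalysed C–H borylation/oxidation para to its methyl group. The ring A phenol is pentanoylated; the ring B phenol is formylated beside its methoxy group and butanoylated. The halves are joined by reductive Friedel–Crafts alkylation, one irradiation moves both acyl groups, and fluoride frees the last phenol.
- The ring B oxygen that ends between butanoyl and methyl travels as a TIPS ether and not as a second methyl ether. Once the neighbouring phenol has chelated the new ketone, a methyl ether there could no longer be cleaved selectively beside the methoxy group that must stay.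
- Stereochemistry: the target is achiral and nothing has to be set. The one stereogenic carbinol carbon on the way is racemic and is reduced to CH2 in the same flask.

Key step: step 10

Remark on the chemistry: the target is treated as the fully phenolic (acylphenol) tautomer; ring A is the pentanoyl-bearing ring, ring B the butanoyl- and methoxy-bearing ring.

**Route**

Step 1
Reactants: 1 2-methylbenzene-1,3-diol (2-methylresorcinol)
Product: 2 2,6-bis[tert-butyl(dimethyl)silyloxy]toluene
Conditions: TBSCl (2.3 equiv), imidazole, DMF, rt
Reagents that add atoms: tert-butyldimethylsilyl chloride, CC(C)(C)[Si](C)(C)Cl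
Why: Imidazole-promoted silylation of phenols should cap both hydroxyl groups, which keeps O–H bonds away from the boron reagent and leaves the later acylation only one oxygen to find.

Step 2
Reactants: 2 2,6-bis[tert-butyl(dimethyl)silyloxy]toluene
Product: 4 3,5-bis[tert-butyl(dimethyl)silyloxy]-4-methylphenol, via aryl pinacol boronate 3 (not isolated)
Conditions: [Ir(OMe)(cod)]2 (1.5 mol %), 4,4'-di-tert-butyl-2,2'-bipyridine (3 mol %), B2pin2 (0.6 equiv), THF, 80 °C; then Oxone (2KHSO5·KHSO4·K2SO4), acetone–H2O, rt, 10 min
Reagents that add atoms: bis(pinacolato)diboron, CC1(C)OB(OC1(C)C)B1OC(C)(C)C(C)(C)O1 (boron of 3 only); potassium peroxymonosulfate from Oxone, [K+].[O-]S(=O)(=O)OO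
Why: Iridium-catalysed C–H borylation is governed by sterics and should engage only the ring C–H that has hydrogen on both sides (para to methyl, meta to both silyloxy groups), and oxidation of the C–B bond with Oxone (one-pot borylation/oxidation to a phenol) should place the third oxygen exactly there.

Step 3
Reactants: 4 3,5-bis[tert-butyl(dimethyl)silyloxy]-4-methylphenol; 5 pentanoyl chloride
Product: 6 3,5-bis[tert-butyl(dimethyl)silyloxy]-4-methylphenyl pentanoate
Conditions: Et3N, DMAP (cat.), CH2Cl2, 0 °C
Reagents that add atoms: none
Why: DMAP-catalysed O-acylation of the single free phenol should give the pentanoate with no regiochemical choice to make.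

Step 4
Reactants: 6 3,5-bis[tert-butyl(dimethyl)silyloxy]-4-methylphenyl pentanoate
Product: 7 3,5-dihydroxy-4-methylphenyl pentanoate
Conditions: HF·pyridine, THF, 0 °C to rt
Reagents that add atoms: none
Why: Fluoride-driven desilylation of the aryl silyl ethers under non-basic conditions should free both phenols without generating a phenoxide that could transfer or hydrolyse the aryl ester.

Step 5
Reactants: 8 3-methoxy-2-methylphenol
Product: 9 (3-methoxy-2-methylphenoxy)tri(propan-2-yl)silane
Conditions: TIPSCl, imidazole, DMF, 40 °C
Reagents that add atoms: chlorotri(propan-2-yl)silane, CC(C)[Si](Cl)(C(C)C)C(C)C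
Why: Silylation of the phenol with the bulky TIPS group should mark this oxygen as the one to be unmasked last and later screen the ring carbon next to it.

Step 6
Reactants: 9 (3-methoxy-2-methylphenoxy)tri(propan-2-yl)silane
Product: 11 3-methoxy-4-methyl-5-[tri(propan-2-yl)silyloxy]phenol, via aryl pinacol boronate 10 (not isolated)
Conditions: [Ir(OMe)(cod)]2 (1.5 mol %), 4,4'-di-tert-butyl-2,2'-bipyridine (3 mol %), B2pin2 (0.6 equiv), THF, 80 °C; then Oxone (2KHSO5·KHSO4·K2SO4), acetone–H2O, rt, 10 min
Reagents that add atoms: bis(pinacolato)diboron, CC1(C)OB(OC1(C)C)B1OC(C)(C)C(C)(C)O1 (boron of 10 only); potassium peroxymonosulfate from Oxone, [K+].[O-]S(=O)(=O)OO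
Why: As in step 2, sterically controlled iridium-catalysed C–H borylation should select the only C–H that is not ortho to a substituent (para to methyl), and Oxone oxidation should turn the boronate into the phenol.

Step 7
Reactants: 11 3-methoxy-4-methyl-5-[tri(propan-2-yl)silyloxy]phenol
Product: 12 6-hydroxy-2-methoxy-3-methyl-4-[tri(propan-2-yl)silyloxy]benzaldehyde
Conditions: MgCl2, Et3N, (CH2O)n, MeCN, reflux
Reagents that add atoms: paraformaldehyde (as formaldehyde), C=O
Why: The Casnati–Skattebøl ortho-formylation runs through a magnesium phenoxide that delivers formaldehyde only to a carbon ortho to the phenol oxygen, and of the two such carbons the one beside the small methoxy group should react while the one beside the TIPS ether is screened; a second formaldehyde then oxidises the benzylic alkoxide to the aldehyde.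

Step 8
Reactants: 12 6-hydroxy-2-methoxy-3-methyl-4-[tri(propan-2-yl)silyloxy]benzaldehyde; 13 butanoyl chloride
Product: 14 2-formyl-3-methoxy-4-methyl-5-[tri(propan-2-yl)silyloxy]phenyl butanoate
Conditions: Et3N, DMAP (cat.), CH2Cl2, 0 °C to rt
Reagents that add atoms: none
Why: DMAP-catalysed acylation of the salicylaldehyde-type phenol should give the aryl butanoate, the aldehyde being inert to the acyl chloride.

Step 9
Reactants: 7 3,5-dihydroxy-4-methylphenyl pentanoate (2 equiv); 14 2-formyl-3-methoxy-4-methyl-5-[tri(propan-2-yl)silyloxy]phenyl butanoate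
Product: 16 2-[[2-(butanoyloxy)-6-methoxy-5-methyl-4-[tri(propan-2-yl)silyloxy]phenyl]methyl]-3,5-dihydroxy-4-methylphenyl pentanoate, via diarylmethanol 15 (not isolated)
Conditions: CF3CO2H, Et3SiH (3 equiv), CH2Cl2, 0 °C to rt
Reagents that add atoms: none
Why: In this reductive Friedel–Crafts alkylation (acid-promoted hydroxyalkylation followed by ionic hydrogenation) the protonated aldehyde should be attacked by the resorcinol-type ring of 7 at one of its two equivalent C–H positions, the doubly aryl-stabilised cation from carbinol 15 should take hydride from Et3SiH, and the aryl esters and the aryl TIPS ether are stable to CF3CO2H.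

Step 10
Reactants: 16 2-[[2-(butanoyloxy)-6-methoxy-5-methyl-4-[tri(propan-2-yl)silyloxy]phenyl]methyl]-3,5-dihydroxy-4-methylphenyl pentanoate
Product: 17 1-[3-[[3-butanoyl-2-hydroxy-6-methoxy-5-methyl-4-[tri(propan-2-yl)silyloxy]phenyl]methyl]-2,4,6-trihydroxy-5-methylphenyl]pentan-1-one
Conditions: hν (254 nm, low-pressure Hg lamp, quartz, thin-layer or flow cell), degassed MeCN, 5 mM, 20 °C
Reagents that add atoms: none
Why: Excitation of each aryl ester should break its oxygen–acyl bond homolytically to a phenoxyl/acyl radical pair held in the solvent cage, and recombination at the ring carbon ortho to that oxygen followed by tautomerisation gives the hydrogen-bonded ortho-hydroxyaryl ketone. The closest known reaction is the photo-Fries rearrangement of aryl alkanoates, here running independently on both rings in one irradiation. No ring is closed and no stereocentre is formed. The step needs each acyl group to enter one carbon only, and the substrate secures this because each ring has a single C–H, ortho to its ester oxygen, while the other ortho carbon (CH2 bridge) and the para carbon (methyl) are substituted, so recombination there gives dienones that cannot tautomerise and fall back to the ester. It also needs the pentanoyl group to stay on ring A and the butanoyl group on ring B, which in-cage recombination ensures, whereas a Lewis-acid Fries reaction on the diester could exchange them. The product ketones shed excitation by proton transfer within their hydrogen bond and should therefore accumulate without further photochemistry.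

Step 11
Reactants: 17 1-[3-[[3-butanoyl-2-hydroxy-6-methoxy-5-methyl-4-[tri(propan-2-yl)silyloxy]phenyl]methyl]-2,4,6-trihydroxy-5-methylphenyl]pentan-1-one
Product: 18 1-[3-[(3-butanoyl-2,4-dihydroxy-6-methoxy-5-methylphenyl)methyl]-2,4,6-trihydroxy-5-methylphenyl]pentan-1-one (CNP0210501.0)
Conditions: HF·pyridine, THF, 0 °C to rt
Reagents that add atoms: none
Why: In this fluoride desilylation the TIPS ether now lies ortho to the butanoyl ketone, so its phenoxide is a good leaving group and the Si–O bond should cleave under mild acidic fluoride conditions that leave the methyl ether, both ketones and the diarylmethane untouched.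

**Compound list**

1 | 2-methylbenzene-1,3-diol (2-methylresorcinol) | Cc1c(O)cccc1O | starting material
2 | 2,6-bis[tert-butyl(dimethyl)silyloxy]toluene | Cc1c(O[Si](C)(C)C(C)(C)C)cccc1O[Si](C)(C)C(C)(C)C | intermediate
3 | 2-[3,5-bis[tert-butyl(dimethyl)silyloxy]-4-methylphenyl]-4,4,5,5-tetramethyl-1,3,2-dioxaborolane (formed in the flask, not isolated) | Cc1c(O[Si](C)(C)C(C)(C)C)cc(B2OC(C)(C)C(C)(C)O2)cc1O[Si](C)(C)C(C)(C)C | intermediate
4 | 3,5-bis[tert-butyl(dimethyl)silyloxy]-4-methylphenol | Cc1c(O[Si](C)(C)C(C)(C)C)cc(O)cc1O[Si](C)(C)C(C)(C)C | intermediate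
5 | pentanoyl chloride | CCCCC(Cl)=O | starting material
6 | 3,5-bis[tert-butyl(dimethyl)silyloxy]-4-methylphenyl pentanoate | CCCCC(=O)Oc1cc(O[Si](C)(C)C(C)(C)C)c(C)c(O[Si](C)(C)C(C)(C)C)c1 | intermediate
7 | 3,5-dihydroxy-4-methylphenyl pentanoate | CCCCC(=O)Oc1cc(O)c(C)c(O)c1 | intermediate
8 | 3-methoxy-2-methylphenol | COc1cccc(O)c1C | starting material
9 | (3-methoxy-2-methylphenoxy)tri(propan-2-yl)silane | COc1cccc(O[Si](C(C)C)(C(C)C)C(C)C)c1C | intermediate
10 | 2-[3-methoxy-4-methyl-5-[tri(propan-2-yl)silyloxy]phenyl]-4,4,5,5-tetramethyl-1,3,2-dioxaborolane (formed in the flask, not isolated) | COc1cc(B2OC(C)(C)C(C)(C)O2)cc(O[Si](C(C)C)(C(C)C)C(C)C)c1C | intermediate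
11 | 3-methoxy-4-methyl-5-[tri(propan-2-yl)silyloxy]phenol | COc1cc(O)cc(O[Si](C(C)C)(C(C)C)C(C)C)c1C | intermediate
12 | 6-hydroxy-2-methoxy-3-methyl-4-[tri(propan-2-yl)silyloxy]benzaldehyde | COc1c(C=O)c(O)cc(O[Si](C(C)C)(C(C)C)C(C)C)c1C | intermediate
13 | butanoyl chloride | CCCC(Cl)=O | starting material
14 | 2-formyl-3-methoxy-4-methyl-5-[tri(propan-2-yl)silyloxy]phenyl butanoate | CCCC(=O)Oc1cc(O[Si](C(C)C)(C(C)C)C(C)C)c(C)c(OC)c1C=O | intermediate
15 | 2-[[2-(butanoyloxy)-6-methoxy-5-methyl-4-[tri(propan-2-yl)silyloxy]phenyl](hydroxy)methyl]-3,5-dihydroxy-4-methylphenyl pentanoate (racemic carbinol, formed in the flask, not isolated) | CCCCC(=O)Oc1cc(O)c(C)c(O)c1C(O)c1c(OC(=O)CCC)cc(O[Si](C(C)C)(C(C)C)C(C)C)c(C)c1OC | intermediate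
16 | 2-[[2-(butanoyloxy)-6-methoxy-5-methyl-4-[tri(propan-2-yl)silyloxy]phenyl]methyl]-3,5-dihydroxy-4-methylphenyl pentanoate | CCCCC(=O)Oc1cc(O)c(C)c(O)c1Cc1c(OC(=O)CCC)cc(O[Si](C(C)C)(C(C)C)C(C)C)c(C)c1OC | intermediate
17 | 1-[3-[[3-butanoyl-2-hydroxy-6-methoxy-5-methyl-4-[tri(propan-2-yl)silyloxy]phenyl]methyl]-2,4,6-trihydroxy-5-methylphenyl]pentan-1-one | CCCCC(=O)c1c(O)c(C)c(O)c(Cc2c(O)c(C(=O)CCC)c(O[Si](C(C)C)(C(C)C)C(C)C)c(C)c2OC)c1O | intermediate
18 | 1-[3-[(3-butanoyl-2,4-dihydroxy-6-methoxy-5-methylphenyl)methyl]-2,4,6-trihydroxy-5-methylphenyl]pentan-1-one | CCCCC(=O)c1c(O)c(C)c(O)c(Cc2c(O)c(C(=O)CCC)c(O)c(C)c2OC)c1O | target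

**Step count**

Total: 11 steps. Longest linear sequence: 7 steps (steps 1–4 or steps 5–8, then steps 9–11).

**Steps most likely to fail**

Step 10 (double photo-Fries shift). Acyl radicals may escape from the solvent cage, so that an acyl group is lost and a free phenol is left. The second shift may stall because the first-formed hydroxy ketone absorbs most of the light. Recombination at the ring B carbon may be slowed by the neighbouring silyl ether. The fallback sets out from 7 and 14 and returns at 17; it separates the two shifts. Ester 7 alone would be rearranged by a Lewis-acid Fries reaction (AlCl3, PhNO2, 60 °C), where exchange of acyl groups is impossible because only one is present, to give 1-(2,4,6-trihydroxy-3-methylphenyl)pentan-1-one F1. F1 would be alkylated at its single ring C–H with aldehyde 14 under the Et3SiH/CF3CO2H conditions of step 9 to give 3-methoxy-4-methyl-2-[(2,4,6-trihydroxy-3-methyl-5-pentanoylphenyl)methyl]-5-[tri(propan-2-yl)silyloxy]phenyl butanoate F2. The one remaining butanoate of F2 would then be moved to the only unsubstituted ring carbon with TiCl4 in CH2Cl2, which gives 17. Loss of the TIPS group under the Lewis acid would only deliver 18 directly.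

Step 9 (reductive Friedel–Crafts alkylation). The silane may reduce the protonated aldehyde before the arene has added, giving the methyl arene. The product may be alkylated a second time at its remaining ring A C–H. The benzylic cation may be captured by a second molecule of 7. The fallback sets out from 14 and returns at 16; it prepares the electrophile at the alcohol oxidation level first. BH3·THF at −20 °C, a neutral hydride donor that forms no alkoxide able to pull the butanoyl group onto the benzylic oxygen, would give 2-(hydroxymethyl)-3-methoxy-4-methyl-5-[tri(propan-2-yl)silyloxy]phenyl butanoate F3. F3 would then be ionised with catalytic BF3·OEt2 in CH2Cl2 at −40 °C in the presence of excess 7 (Friedel–Crafts benzylation with no silane in the flask) to give 16.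

Step 7 (ortho-formylation). The formyl group may enter the other ortho carbon, which lies para to the methoxy group and is electronically competitive, so steric screening by the silyl ether may not fully decide the position. The silyl ether may also be partly lost on prolonged heating. The fallback sets out from 11 and returns at 12; it uses directed ortho-metalation. The phenol would be converted with MOMCl and iPr2NEt into [3-methoxy-5-(methoxymethoxy)-2-methylphenoxy]tri(propan-2-yl)silane F4. n-BuLi/TMEDA in THF at 0 °C would remove the ring hydrogen flanked by the two coordinating groups (OMOM and OMe), the other candidate being flanked by the bulky, non-coordinating TIPS ether, and DMF would give 2-methoxy-6-(methoxymethoxy)-3-methyl-4-[tri(propan-2-yl)silyloxy]benzaldehyde F5. Dilute HCl in THF–iPrOH would cleave the MOM acetal ortho to the formyl group and give 12.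

**Further compounds**

F1 | step 10 | 1-(2,4,6-trihydroxy-3-methylphenyl)pentan-1-one | CCCCC(=O)c1c(O)cc(O)c(C)c1O
F2 | step 10 | 3-methoxy-4-methyl-2-[(2,4,6-trihydroxy-3-methyl-5-pentanoylphenyl)methyl]-5-[tri(propan-2-yl)silyloxy]phenyl butanoate | CCCCC(=O)c1c(O)c(C)c(O)c(Cc2c(OC(=O)CCC)cc(O[Si](C(C)C)(C(C)C)C(C)C)c(C)c2OC)c1O
F3 | step 9 | 2-(hydroxymethyl)-3-methoxy-4-methyl-5-[tri(propan-2-yl)silyloxy]phenyl butanoate | CCCC(=O)Oc1cc(O[Si](C(C)C)(C(C)C)C(C)C)c(C)c(OC)c1CO
F4 | step 7 | [3-methoxy-5-(methoxymethoxy)-2-methylphenoxy]tri(propan-2-yl)silane | COCOc1cc(OC)c(C)c(O[Si](C(C)C)(C(C)C)C(C)C)c1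
F5 | step 7 | 2-methoxy-6-(methoxymethoxy)-3-methyl-4-[tri(propan-2-yl)silyloxy]benzaldehyde | COCOc1cc(O[Si](C(C)C)(C(C)C)C(C)C)c(C)c(OC)c1C=O
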